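Atom labels C1–C26 follow the order of the atoms in the target SMILES (C1 = isopropenyl CH2; O8 and O12 are the ketone oxygens, O21 and O25 the phenol oxygens).

## Structural features

The target is a pentacyclic C22 hydroquinone. A cyclohexane-1,4-dione ring (C6, C7, C9, C10, C11, C13) is cis-fused through C6–C13 to an indane (C13, C6, C18, C19, C26 and the benzene ring). C5–C4 bridges C6 and C9, so C7 is the one-carbon bridge of a bicyclo[3.2.1]octan-8-one; C14–C15(CH3)=C17 bridges C13 and C18, giving a benzo-fused bicyclo[3.2.1]octadiene that shares C6 and C13 with the first bicycle. There are five stereocentres: C6 and C13 are vicinal quaternary carbons (C13 also benzylic and α to the C11 ketone), C18 and C9 are bridgeheads fixed by the cages, and C4 carries an exo isopropenyl group. The independent elements are therefore the absolute configuration, the C6/C13 relationship (C5, C14 and C17 on one face of the indane; C7 and C11 on the other) and C4. Fragile groups are the free hydroquinone (air, oxidants), the isopropenyl and C15=C17 alkenes (acid) and the 1,4-dione, whose methylenes C9 and C10 are almost equivalent. The real difficulty is threefold: three carbon substituents on one face at contiguous C13, C6 and C18; telling C6 from C9 and C9 from C10 in enolate chemistry; and the C4–C9 bond, which as an enolate alkylation would be a five-membered closure through the carbonyl carbon and is stereoelectronically disfavoured. The key step exploits the 1,4-placement of oxygen on C11 and C7 in the six-membered ring fused to the indane at C6–C13: with C11=C13 as an enol ether, that ring is the cyclohexene retron of a [4+2] addition between the diene C10=C11–C13=C6 and a ketene equivalent supplying C9 and C7.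

## Logic of the disconnections

33 ⇒ 31. The two O–H bonds of the hydroquinone become O–CH3. The hydroquinone is the most sensitive function and is masked until the end. The forward step must remove two aryl methyl ethers without acid, so it runs oxidatively through 32 and a reduction.

31 ⇒ 30. Cut C4–C9 (and the C10–H bond). The isopropenyl group next to C4 is the mark of an allylic radical adding through its inner terminus, and C9 becomes the β-carbon of an ene-dione. This removes one bicycle and the stereocentres C4 and C9. The forward step needs 5-exo closure at C9 rather than C10, an exo isopropenyl group, and a radical rather than an enolate.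

30 ⇒ 29. Cut C17–C18. C18 is the only benzylic CH2 on an electron-rich ring, so it can be made cationic by hydride abstraction; a vinylsilane on the C13 arm fixes both the alkene position and, through the tether, the C18 configuration. This removes the second bridged ring. C6 must already be quaternary, so that its configuration comes from the cis-fusion and not from the cage.

29 ⇒ 26 + 27. Cut C5–C6. In 26 the C9=C10 bond removes every other acidic C–H, so C6 is the only enolisable carbon. The gain is a quaternary centre from a commercial four-carbon bis-electrophile. The forward step demands attack at the right terminus of 27 and entry cis to C14.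

26 ⇒ 24 ⇒ 22. The C7 carbonyl is traced to a spiro-oxirane (C7–O and C7–CH2), and C9=C10 to dehydrogenation of the C11 ketone, which in 22 can only enolise towards C10. Keeping C7 tetrahedral until C13 is quaternary protects the single stereocentre C6 from epimerisation.

22 ⇒ 14 + 20. Cut C13–C14. The silyl enol ether of 14 is the regiodefined C13 nucleophile. C6–H and the quaternary C7 must steer the side chain to the face of H6.

14 ⇒ 12. Functional-group change only: the formyl carbon and bromine of 12 become the oxirane.

12 ⇒ 8 + 11. Cut C9–C10 and C6–C7 (the key step). One ring, two bonds and the first stereocentres are made from two achiral partners. The forward step needs regio-, endo- and facial control.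

8 ⇒ 6 ⇒ 4 ⇒ 1 + 2. Cut the O–Si bond, then C13=C6 (dehydration), then the C13–C11 bond to the ketone of 1. 11 ⇒ 9 (C–Br). 20 ⇒ 19 ⇒ 17 ⇒ 15 (C–Br, C–Si, then C15–CH3 and C17–I across the alkyne).

## Other disconnections considered

Alternative 1: Cut C4–C9 with a temporary C2–C9 bond. The diazoketone A1 would be decomposed by a chiral dirhodium tetracarboxylate such as Rh2(PTTL)4 (divalent rhodium; ligand enantiomer chosen for the drawn configuration of A2), and the carbenoid would add to the prenyl alkene to give the gem-dimethylcyclopropane A2; later homo-1,5-hydrogen shift of the cyclopropyl ketone would release the exo isopropenyl group.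
- In favour: C4 and C9 are set by the catalyst in one step, the exo configuration follows stereospecifically from the cis-fused cyclopropane, and there is no C9/C10 ambiguity. On C4 this is better than the radical closure of the chosen plan.
- Against: A2 still lacks the aryl ring, C10, C11 and the C15 methyl. C6 becomes stereogenic only when the two enone arms of the spiro-dienone are differentiated, under remote control from C4 and C9; C13 must then be made quaternary by two successive additions. Diazo handling and competing attack of the carbenoid on the dienone add risk.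
- Comparison: the chosen plan is stronger on C6, C13 and C18 and starts with the arene in place. Step economy is at best equal.

Alternative 2: Cut C6–C18 and C13–C26. Protonation of the diene in the linked phenol A3 would give an allyl/benzyl cation that attacks the prenylated carbon ipso, and the resulting dienone would be trapped by the dimethoxyphenyl ring to give A4.
- In favour: two bonds, two rings and three stereocentres, both quaternary carbons included, arise in one operation from a flat precursor. In step economy this is better than the chosen plan. A4 also has C10=C11 as an enol ether, so C9 is already distinguished from C10, which is a real advantage for the last ring.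
- Against: absolute configuration would have to come from a chiral acid acting on a free cation; the ortho-prenyl phenol of A3 is prone to chroman formation under acid; ipso attack must beat ortho attack.
- Comparison: mechanistically it is the less predictable plan and it gives racemic material unless the cascade can be made enantioselective.

Alternative 3: Cut C18–C19 and C13–C26. Hydroquinone A7 would add to the bicyclic cross-conjugated dienone A5, first at C18 and then, through the neighbouring ring carbon, at C13, to give A6.
- In favour: no phenol protecting groups are needed (better than the chosen plan); C6 could come from an asymmetric Robinson annulation; C11 is carried as a silyl ether, so C9 is the only ketone α-methylene when the last ring is closed (again better). The route is probably shorter.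
- Against: the second addition makes a quaternary carbon next to a quaternary carbon at a β,β-disubstituted enone position and is reversible; O-attack and oxidation of the hydroquinone compete; the C15 ketone must later be turned regioselectively into C15(CH3)=C17.
- Comparison: equal or better in step count if the double addition works. The chosen plan avoids that uncertainty because both aryl–carbon bonds exist in the starting indanone.

Key step: step 5

Assumption: the facial sense of the oxazaborolidinium catalyst is taken from the accepted model for 2-substituted acroleins; on that basis the (R)-catalyst is specified, and its antipode would be used if the sense were the opposite.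

Remark on the structures: no error was found in the precursor 8 or the adduct 12. The C7 descriptor of 12 corresponds to an endo formyl group; the catalyst sets C7 directly and C6 through the endo approach. Precursor 8 is kept unchanged: the methyl ethers later activate C18 and are removed oxidatively.

Remark on the sequence after the key step: C13 is alkylated before C7 becomes a ketone (otherwise C6–H, the only stereocentre, would be α to a ketone and allylic). C6 is alkylated on an ene-dione, so no other position can enolise. The bridgehead C18 is made by cation capture, not by ketone addition and deoxygenation. The methyl ethers are removed oxidatively, not with a Lewis acid.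

## Steps

Step 1
Reactants: 1 4,7-dimethoxy-2,3-dihydro-1H-inden-1-one; 2 ethyl vinyl ether
Product: 4 1-(1-ethoxyvinyl)-4,7-dimethoxy-2,3-dihydro-1H-inden-1-ol (racemic), via 1-ethoxyvinyllithium 3 (not isolated)
Conditions: 2, t-BuLi, THF, −78 → 0 °C; CeCl3, −78 °C; then 1, −78 °C; H2O
Reagents that add atoms: none
Why: 1,2-addition of an α-alkoxyvinyl organometallic (acyl-anion equivalent) to an aryl ketone; the organocerium suppresses enolisation of the hindered indanone; the carbinol centre is racemic and is destroyed in step 2.

Step 2
Reactants: 4 1-(1-ethoxyvinyl)-4,7-dimethoxy-2,3-dihydro-1H-inden-1-ol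
Product: 6 1-(4,7-dimethoxy-1H-inden-3-yl)ethan-1-one, via hydroxy ketone 5 (not isolated)
Conditions: 1 M HCl, THF, rt; then SOCl2, pyridine, CH2Cl2, 0 °C
Reagents that add atoms: water, SMILES O
Why: acid hydrolysis of the enol ether to the α-hydroxy methyl ketone, then dehydration of the tertiary alcohol via its chlorosulfite; only the ring CH2 carries β-hydrogen, so the conjugated C13=C6 alkene is the sole product.

Step 3
Reactants: 6 1-(4,7-dimethoxy-1H-inden-3-yl)ethan-1-one
Product: 8 3-[1-(tert-butyldimethylsilyloxy)vinyl]-4,7-dimethoxy-1H-indene, via lithium dienolate 7 (not isolated)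
Conditions: LiN(i-Pr)2 (1.1 equiv), THF, −78 °C (6 added slowly to the base); TBSOTf, −78 °C; Et3N-buffered work-up
Reagents that add atoms: tert-butyldimethylsilyl trifluoromethanesulfonate, CC(C)(C)[Si](C)(C)OS(=O)(=O)C(F)(F)F
Why: kinetic α′-deprotonation of the enone at the methyl group and O-silylation give the cross-conjugated 2-silyloxydiene; inverse addition keeps free ketone, whose C18 protons are acidic, at a minimum.

Step 4
Reactants: 9 acrolein
Product: 11 2-bromoacrolein, via 2,3-dibromopropanal 10 (not isolated)
Conditions: Br2, CH2Cl2, 0 °C; then Et3N, 0 °C → rt; distilled and used fresh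
Reagents that add atoms: bromine, BrBr
Why: bromine addition to the enal and base-induced loss of HBr from the α,β-dibromo aldehyde; the standard preparation of this dienophile.

Step 5
Reactants: 8 3-[1-(tert-butyldimethylsilyloxy)vinyl]-4,7-dimethoxy-1H-indene; 11 2-bromoacrolein
Product: 12 (1S,9aS)-1-bromo-4-(tert-butyldimethylsilyloxy)-5,8-dimethoxy-2,3,9,9a-tetrahydro-1H-fluorene-1-carbaldehyde
Conditions: (R)-3,3-diphenyl-1-(2-methylphenyl)tetrahydro-1H,3H-pyrrolo[1,2-c][1,3,2]oxazaborole (20 mol %), (CF3SO2)2NH (18 mol %), CH2Cl2, −78 °C; Et3N quench; Et3N-deactivated silica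
Reagents that add atoms: none
Why: Normal-demand [4+2] cycloaddition of the electron-rich 2-silyloxydiene with the enal bound to the oxazaborolidinium ion (formyl C–H···O contact, s-trans enal stacked on the neighbouring phenyl group), concerted but asynchronous with C10–C9 bonding in advance; a stepwise Michael/ring-closure path would give the same adduct. The closest known reactions are oxazaborolidinium-catalysed Diels–Alder additions of 2-bromoacrolein and 2-methylacrolein to 2-silyloxy-1,3-dienes and to cyclopentadiene. Ring C6–C7–C9–C10–C11–C13 closes in one suprafacial/suprafacial event, so H6 and the C7 substituents come out with a fixed relative configuration. C7 is set by the catalyst, which should expose only the Si face of the bound enal; C6 is set by the endo position of the catalyst-bound formyl group, which decides which face of the indene terminus meets that enal face. Regiochemistry is secured by the silyloxy group on C11, which puts the largest HOMO coefficient on C10 and pairs it with the enal β-carbon C9. High endo selectivity is needed as well as facial selectivity, because an exo adduct formed on the same enal face has the opposite C6 configuration and would erode optical purity once C7 is trigonal; the two are diastereomers here and are separated at this stage. Low temperature and the bulky silyl group suppress silyl transfer and acid cleavage of the tetrasubstituted enol ether.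

Step 6
Reactants: 12 (1S,9aS)-1-bromo-4-(tert-butyldimethylsilyloxy)-5,8-dimethoxy-2,3,9,9a-tetrahydro-1H-fluorene-1-carbaldehyde
Product: 14 4′-(tert-butyldimethylsilyloxy)-5′,8′-dimethoxy-2′,3′,9′,9a′-tetrahydrospiro[oxirane-2,1′-fluorene] (oxirane O cis to the 9′-CH2, oxirane CH2 cis to H-9a′), via bromohydrin 13 (not isolated)
Conditions: NaBH4, MeOH–THF, −20 °C; then K2CO3, 0 °C → rt
Reagents that add atoms: none
Why: chemoselective hydride reduction of the aldehyde, then 3-exo-tet Williamson closure of the bromohydrin with inversion at C7; C7 stays tetrahedral, so C6–H is not acidic, and the mild base leaves the silyl enol ether intact.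

Step 7
Reactants: 15 prop-2-yn-1-ol
Product: 17 (Z)-3-iodo-2-methylprop-2-en-1-ol, via vinylmagnesium chelate 16 (not isolated)
Conditions: MeMgBr (2.5 equiv), CuI (10 mol %), THF, −10 °C → rt; then I2, −20 °C; aq. Na2S2O3
Reagents that add atoms: methylmagnesium bromide, C[Mg]Br; iodine, II
Why: alkoxide-directed anti-carbomagnesiation of the propargylic alcohol puts methyl on C15 and magnesium on C17 cis to the CH2O group; iodinolysis with retention gives the Z vinyl iodide.

Step 8
Reactants: 17 (Z)-3-iodo-2-methylprop-2-en-1-ol
Product: 19 (Z)-2-methyl-3-(trimethylsilyl)prop-2-en-1-ol, via bis-silyl compound 18 (not isolated)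
Conditions: t-BuLi (3.1 equiv), Et2O, −78 °C; Me3SiCl (2.5 equiv), −78 °C → rt; aq. citric acid
Reagents that add atoms: chlorotrimethylsilane, C[Si](C)(C)Cl
Why: iodine–lithium exchange with retention of alkene geometry, C- and O-silylation, and selective hydrolysis of the O–Si bond on work-up; silicon cis to C14 is what step 14 requires.

Step 9
Reactants: 19 (Z)-2-methyl-3-(trimethylsilyl)prop-2-en-1-ol
Product: 20 (Z)-(3-bromo-2-methylprop-1-en-1-yl)trimethylsilane
Conditions: CBr4, PPh3, CH2Cl2, 0 °C
Reagents that add atoms: carbon tetrabromide, BrC(Br)(Br)Br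
Why: Appel bromination of a primary allylic alcohol under neutral conditions, which spares the vinylsilane and the alkene geometry.

Step 10
Reactants: 14 spiro-oxirane silyl enol ether; 20 (Z)-(3-bromo-2-methylprop-1-en-1-yl)trimethylsilane
Product: 22 5′,8′-dimethoxy-4a′-[(Z)-2-methyl-3-(trimethylsilyl)prop-2-enyl]-2′,3′,9′,9a′-tetrahydrospiro[oxirane-2,1′-fluoren]-4′(4a′H)-one (side chain on C13 cis to H6), via sulfonium enolate 21 (not isolated)
Conditions: (Me2N)3S+ Me3SiF2− (1.1 equiv), THF, −78 °C; then 20 (1.5 equiv), −78 → −20 °C
Reagents that add atoms: none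
Why: fluoride cleavage of the silyl enol ether releases the regiodefined, aryl-conjugated enolate, which is C-alkylated by the allylic bromide (fluoride-mediated regiospecific alkylation of silyl enol ethers); the electrophile enters anti to the quaternary spiro carbon C7, that is syn to H6, the only face that leads to a cis-fused hexahydrofluorenone, so C13 takes its configuration from C6.

Step 11
Reactants: 22 cis-fused keto oxirane
Product: 24 5′,8′-dimethoxy-4a′-[(Z)-2-methyl-3-(trimethylsilyl)prop-2-enyl]-9′,9a′-dihydrospiro[oxirane-2,1′-fluoren]-4′(4a′H)-one (C9=C10 enone), via lithium enolate 23 (not isolated)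
Conditions: LiN(i-Pr)2, THF, −78 °C; then PhS(Cl)=N-t-Bu, −78 °C
Reagents that add atoms: none
Why: Mukaiyama one-pot dehydrogenation; C10 is the only enolisable position of this ketone, and sulfinimidoylation of the enolate followed by syn-elimination at −78 °C installs C9=C10 without touching the oxirane.

Step 12
Reactants: 24 enone oxirane
Product: 26 5,8-dimethoxy-4a-[(Z)-2-methyl-3-(trimethylsilyl)prop-2-enyl]-9,9a-dihydro-1H-fluorene-1,4(4aH)-dione (cis ring fusion), via diol 25 (not isolated)
Conditions: H5IO6 (2 equiv), THF–H2O, 0 °C → rt
Reagents that add atoms: water, SMILES O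
Why: acid-catalysed hydrolysis of the 2,2-disubstituted oxirane (either regiochemistry gives the same glycol) and periodate glycol cleavage in one flask excise the former formyl carbon and unveil the C7 ketone; in the resulting ene-dione C6–H is the only acidic C–H, and its configuration no longer matters because C13 is fixed.

Step 13
Reactants: 26 ene-dione; 27 (E)-1,4-dibromo-2-methylbut-2-ene
Product: 29 9a-[(E)-4-bromo-3-methylbut-2-enyl]-5,8-dimethoxy-4a-[(Z)-2-methyl-3-(trimethylsilyl)prop-2-enyl]-9,9a-dihydro-1H-fluorene-1,4(4aH)-dione (the two side chains cis), via lithium enolate 28 (not isolated)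
Conditions: LiN(SiMe3)2 (1.05 equiv), THF, −78 °C; then 27 (4 equiv), −78 → 0 °C
Reagents that add atoms: none
Why: SN2 alkylation of the only possible enolate at the less hindered, prenyl-type CH2Br terminus (C5) of the dibromide; the chain enters cis to C14 because a trans-fused, largely sp2 six-membered ring on a planar indane is prohibitively strained, which sets C6.

Step 14
Reactants: 29 doubly alkylated ene-dione
Product: 30 bridged tetracyclic ene-dione (C14H2–C15(CH3)=C17H bridge from C13 to C18; C6 chain on the side of that bridge)
Conditions: DDQ (1.3 equiv), 2,6-dichloropyridine, 4 Å MS, ClCH2CH2Cl, 0 °C → rt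
Reagents that add atoms: none
Why: Proposed new method: hydride abstraction by DDQ from C18, the only benzylic CH2 and activated by the dimethoxy ring, gives a planar indanyl cation that has no β-hydrogen to lose and is captured on its lower face by the tethered Z vinylsilane at C17 (ipso attack, β-silyl cation at C15); loss of silicon restores C15=C17, so alkene position and C18 configuration are fixed by the tether, and the bridgehead product cannot be oxidised further. The closest known reactions are DDQ-mediated oxidative C–H cyclisations of benzylic ethers onto π-nucleophiles and vinylsilane-terminated cation cyclisations in the endocyclic mode.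

Step 15
Reactants: 30 bridged tetracyclic ene-dione
Product: 31 O21,O25-dimethyl ether of the target
Conditions: (Me3Si)3SiH (1.3 equiv), AIBN (0.2 equiv), PhH (0.01 M), 80 °C, slow addition
Reagents that add atoms: none
Why: bromine abstraction gives an allylic radical whose C4 terminus adds 5-exo-trig to C9 of the ene-dione (allylic radical cyclisation onto an activated alkene), which avoids the disfavoured enolate closure and prefers C9 over C10 by ring size; C9 is fixed by the bridge, the isopropenyl group should take the exo position away from the C10–C11 bridge, and the C10 radical is reduced by the silane.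

Step 16
Reactants: 31 O21,O25-dimethyl ether of the target
Product: 33 CNP0287617.1 (target), via quinone 32 (not isolated)
Conditions: (NH4)2Ce(NO3)6 (2.5 equiv), MeCN–H2O, 0 °C; then Na2S2O4 (aq), EtOAc, rt, under argon
Reagents that add atoms: water, SMILES O
Why: oxidative demethylation of the para-dimethoxyarene by tetravalent cerium gives the para-quinone without the strong acid that would attack the isopropenyl group, and dithionite reduces it to the hydroquinone; no stereocentre is touched.

## Compound list

1 | 4,7-dimethoxy-2,3-dihydro-1H-inden-1-one | COc1ccc(OC)c2c1CCC2=O | starting material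
2 | ethyl vinyl ether | C=COCC | starting material
3 | 1-ethoxyvinyllithium | [Li]C(=C)OCC | intermediate (not isolated)
4 | 1-(1-ethoxyvinyl)-4,7-dimethoxy-2,3-dihydro-1H-inden-1-ol (racemic) | C=C(OCC)C1(O)CCc2c(OC)ccc(OC)c21 | intermediate
5 | 1-(1-hydroxy-4,7-dimethoxy-2,3-dihydro-1H-inden-1-yl)ethan-1-one (racemic) | CC(=O)C1(O)CCc2c(OC)ccc(OC)c21 | intermediate (not isolated)
6 | 1-(4,7-dimethoxy-1H-inden-3-yl)ethan-1-one | CC(=O)C1=CCc2c(OC)ccc(OC)c21 | intermediate
7 | lithium 1-(4,7-dimethoxy-1H-inden-3-yl)ethen-1-olate | [Li]OC(=C)C1=CCc2c(OC)ccc(OC)c21 | intermediate (not isolated)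
8 | 3-[1-(tert-butyldimethylsilyloxy)vinyl]-4,7-dimethoxy-1H-indene | C=C(O[Si](C)(C)C(C)(C)C)C1=CCc2c(OC)ccc(OC)c21 | intermediate
9 | acrolein | C=CC=O | starting material
10 | 2,3-dibromopropanal | O=CC(Br)CBr | intermediate (not isolated)
11 | 2-bromoacrolein | C=C(Br)C=O | intermediate
12 | (1S,9aS)-1-bromo-4-(tert-butyldimethylsilyloxy)-5,8-dimethoxy-2,3,9,9a-tetrahydro-1H-fluorene-1-carbaldehyde (fluorene C1 = C7, C9a = C6; CHO cis to the C9 methylene) | O=C[C@]1(Br)CCC(O[Si](C)(C)C(C)(C)C)=C2c3c(OC)ccc(OC)c3C[C@@H]21 | intermediate
13 | [(1S,9aS)-1-bromo-4-(tert-butyldimethylsilyloxy)-5,8-dimethoxy-2,3,9,9a-tetrahydro-1H-fluoren-1-yl]methanol | OC[C@]1(Br)CCC(O[Si](C)(C)C(C)(C)C)=C2c3c(OC)ccc(OC)c3C[C@@H]21 | intermediate (not isolated)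
14 | 4′-(tert-butyldimethylsilyloxy)-5′,8′-dimethoxy-2′,3′,9′,9a′-tetrahydrospiro[oxirane-2,1′-fluorene], oxirane O cis to the 9′-CH2, oxirane CH2 cis to H-9a′ | O1C[C@]12CCC(O[Si](C)(C)C(C)(C)C)=C3c4c(OC)ccc(OC)c4C[C@@H]32 | intermediate
15 | prop-2-yn-1-ol | C#CCO | starting material
16 | 4-methyl-2,5-dihydro-1,2-oxamagnesole (chelated vinylmagnesium alkoxide) | CC1=C[Mg]OC1 | intermediate (not isolated)
17 | (Z)-3-iodo-2-methylprop-2-en-1-ol | OC/C(C)=C\I | intermediate
18 | (Z)-trimethyl[2-methyl-3-(trimethylsilyloxy)prop-1-en-1-yl]silane | C[Si](C)(C)OC/C(C)=C\[Si](C)(C)C | intermediate (not isolated)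
19 | (Z)-2-methyl-3-(trimethylsilyl)prop-2-en-1-ol | OC/C(C)=C\[Si](C)(C)C | intermediate
20 | (Z)-(3-bromo-2-methylprop-1-en-1-yl)trimethylsilane | BrC/C(C)=C\[Si](C)(C)C | intermediate
21 | tris(dimethylamino)sulfonium C11 enolate of the C7-spiro-oxirane (C11=C13) | O1C[C@]12CCC([O-])=C3c4c(OC)ccc(OC)c4C[C@@H]32.CN(C)[S+](N(C)C)N(C)C | intermediate (not isolated)
22 | 5′,8′-dimethoxy-4a′-[(Z)-2-methyl-3-(trimethylsilyl)prop-2-enyl]-2′,3′,9′,9a′-tetrahydrospiro[oxirane-2,1′-fluoren]-4′(4a′H)-one, C13 side chain cis to H6 | O1C[C@]12CCC(=O)[C@]3(C/C(C)=C\[Si](C)(C)C)c4c(OC)ccc(OC)c4C[C@@H]32 | intermediate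
23 | lithium C10=C11 enolate of 22 | O1C[C@]12CC=C(O[Li])[C@]3(C/C(C)=C\[Si](C)(C)C)c4c(OC)ccc(OC)c4C[C@@H]32 | intermediate (not isolated)
24 | 5′,8′-dimethoxy-4a′-[(Z)-2-methyl-3-(trimethylsilyl)prop-2-enyl]-9′,9a′-dihydrospiro[oxirane-2,1′-fluoren]-4′(4a′H)-one, configuration as in 22 | O1C[C@]12C=CC(=O)[C@]3(C/C(C)=C\[Si](C)(C)C)c4c(OC)ccc(OC)c4C[C@@H]32 | intermediate
25 | 1-hydroxy-1-(hydroxymethyl)-5,8-dimethoxy-4a-[(Z)-2-methyl-3-(trimethylsilyl)prop-2-enyl]-1,4a,9,9a-tetrahydro-4H-fluoren-4-one, C7 configuration undefined | OCC1(O)C=CC(=O)[C@]2(C/C(C)=C\[Si](C)(C)C)c3c(OC)ccc(OC)c3C[C@@H]21 | intermediate (not isolated)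
26 | 5,8-dimethoxy-4a-[(Z)-2-methyl-3-(trimethylsilyl)prop-2-enyl]-9,9a-dihydro-1H-fluorene-1,4(4aH)-dione, cis ring fusion | O=C1C=CC(=O)[C@]2(C/C(C)=C\[Si](C)(C)C)c3c(OC)ccc(OC)c3C[C@@H]21 | intermediate
27 | (E)-1,4-dibromo-2-methylbut-2-ene | BrC/C=C(C)/CBr | starting material
28 | lithium C6=C7 enolate of 26 | [Li]OC1=C2Cc3c(OC)ccc(OC)c3[C@@]2(C/C(C)=C\[Si](C)(C)C)C(=O)C=C1 | intermediate (not isolated)
29 | 9a-[(E)-4-bromo-3-methylbut-2-enyl]-5,8-dimethoxy-4a-[(Z)-2-methyl-3-(trimethylsilyl)prop-2-enyl]-9,9a-dihydro-1H-fluorene-1,4(4aH)-dione, side chains cis | O=C1C=CC(=O)[C@]2(C/C(C)=C\[Si](C)(C)C)c3c(OC)ccc(OC)c3C[C@@]21C/C=C(C)/CBr | intermediate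
30 | bridged tetracyclic ene-dione: C14H2–C15(CH3)=C17H bridge joining C13 and C18, C6 bearing the (E)-4-bromo-3-methylbut-2-enyl chain on the side of that bridge, C7(=O)–C9H=C10H–C11(=O), 1,4-dimethoxyarene | BrC/C(C)=C/C[C@@]23C(=O)C=CC(=O)[C@@]21CC(C)=C[C@@H]3c2c(OC)ccc(OC)c21 | intermediate
31 | O21,O25-dimethyl ether of the target | C=C(C)[C@H]1C[C@@]23C(=O)[C@@H]1CC(=O)[C@@]21CC(C)=C[C@@H]3c2c(OC)ccc(OC)c21 | intermediate
32 | para-quinone of the target skeleton (C20=O, C24=O) | C=C(C)[C@H]1C[C@@]23C(=O)[C@@H]1CC(=O)[C@@]21CC(C)=C[C@@H]3C2=C1C(=O)C=CC2=O | intermediate (not isolated)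
33 | CNP0287617.1 | C=C(C)[C@H]1C[C@@]23C(=O)[C@@H]1CC(=O)[C@@]21CC(C)=C[C@@H]3c2c(O)ccc(O)c21 | target

## Step count and least certain steps

Total: 16 steps. Longest linear sequence: 12 steps (1 → 4 → 6 → 8 → 12 → 14 → 22 → 24 → 26 → 29 → 30 → 31 → 33; steps 1, 2, 3, 5, 6, 10, 11, 12, 13, 14, 15, 16).

Step 14 (riskiest, new method). Hydride abstraction may be slow, or the cation may be diverted before the arm closes on it, for instance by capture by the reduced quinone or by over-oxidation of the electron-rich ring. Fallback with known chemistry, from 29: DDQ in AcOH–CH2Cl2 gives the benzylic acetate F1 (benzylic acetoxylation of an electron-rich alkylarene); F1 is then ionised with BF3·OEt2 in CH2Cl2 at −78 °C in a classical vinylsilane-terminated cyclisation, returning to the route at 30.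

Step 5 (key step). The likely failures are incomplete endo selectivity, a facial sense that does not carry over to this semicyclic diene, and acid-induced silyl transfer from the diene. Exo leakage is the more dangerous, because it becomes enantiomeric erosion after step 12. Fallback, from 8 and 11: a racemic cycloaddition with Me2AlCl gives 12 together with its enantiomer F2; reduction gives 13 and its enantiomer F3; esterification with (S)-2-methoxy-2-phenylacetic acid (DCC, DMAP) gives the diastereomeric esters F4 (from 13) and F5 (from F3), which are separated; K2CO3 in MeOH releases the alkoxide from F4 and closes the oxirane, returning at 14.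

Step 15. The allylic radical may be reduced before it cyclises, the silyl radical may reduce the ene-dione first, or the isopropenyl group may take the endo position. Fallback, from 26: alkylation of enolate 28 with prenyl bromide gives the prenyl ene-dione F6; the cyclisation of step 14 gives the bridged prenyl ene-dione F7; Hantzsch ester (toluene, 80 °C) reduces the ene-dione to the saturated dione F8; oxidative radical cyclisation with Mn(OAc)3·2H2O and Cu(OAc)2·H2O in AcOH at 80 °C (α-keto radical onto the prenyl group, copper-mediated loss of hydrogen to the isopropenyl group) returns at 31. This fallback would need separation from the product of C10 radical closure.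

Step 13. Substitution may occur at the wrong terminus of 27, or on oxygen, or a second enolate may displace the remaining bromide. Fallback, from 26: alkylation of enolate 28 with 2-methyl-2-vinyloxirane under zerovalent palladium catalysis, Pd(PPh3)4 (Tsuji–Trost 1,4-opening of a vinyl epoxide, attack at the vinyl terminus), gives the E allylic alcohol F9, whose single electrophilic site leaves no regiochemical choice; Appel bromination (CBr4, PPh3) returns at 29.

## Further compounds

F1 | step 14 | C18 acetate of 29 (C18 configuration undefined) | O=C1C=CC(=O)[C@]2(C/C(C)=C\[Si](C)(C)C)c3c(OC)ccc(OC)c3C(OC(C)=O)[C@@]21C/C=C(C)/CBr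
F2 | step 5 | enantiomer of 12 (second half of the racemate) | O=C[C@@]1(Br)CCC(O[Si](C)(C)C(C)(C)C)=C2c3c(OC)ccc(OC)c3C[C@H]21
F3 | step 5 | enantiomer of 13 | OC[C@@]1(Br)CCC(O[Si](C)(C)C(C)(C)C)=C2c3c(OC)ccc(OC)c3C[C@H]21
F4 | step 5 | (S)-2-methoxy-2-phenylacetate of 13 | CO[C@H](C(=O)OC[C@]1(Br)CCC(O[Si](C)(C)C(C)(C)C)=C2c3c(OC)ccc(OC)c3C[C@@H]21)c1ccccc1
F5 | step 5 | (S)-2-methoxy-2-phenylacetate of F3 | CO[C@H](C(=O)OC[C@@]1(Br)CCC(O[Si](C)(C)C(C)(C)C)=C2c3c(OC)ccc(OC)c3C[C@H]21)c1ccccc1
F6 | step 15 | 9a-prenyl analogue of 29 | O=C1C=CC(=O)[C@]2(C/C(C)=C\[Si](C)(C)C)c3c(OC)ccc(OC)c3C[C@@]21CC=C(C)C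
F7 | step 15 | bridged prenyl ene-dione (prenyl analogue of 30) | CC(C)=CC[C@@]23C(=O)C=CC(=O)[C@@]21CC(C)=C[C@@H]3c2c(OC)ccc(OC)c21
F8 | step 15 | bridged prenyl 1,4-dione (C9H2–C10H2) | CC(C)=CC[C@@]23C(=O)CCC(=O)[C@@]21CC(C)=C[C@@H]3c2c(OC)ccc(OC)c21
F9 | step 13 | 9a-[(E)-4-hydroxy-3-methylbut-2-enyl] analogue of 29 | O=C1C=CC(=O)[C@]2(C/C(C)=C\[Si](C)(C)C)c3c(OC)ccc(OC)c3C[C@@]21C/C=C(C)/CO
A1 | alternative 1 | 4-(diazoacetyl)-4-(3-methylbut-2-enyl)cyclohexa-2,5-dien-1-one | CC(C)=CCC1(C(=O)C=[N+]=[N-])C=CC(=O)C=C1
A2 | alternative 1 | spiro-fused 6,6-dimethylbicyclo[3.1.0]hexan-2-one dienone | CC1(C)[C@H]2CC3(C=CC(=O)C=C3)C(=O)[C@@H]12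
A3 | alternative 2 | 3-[(E)-4-(2,5-dimethoxyphenyl)-2-methylenebut-3-enyl]-4-methoxy-2-(3-methylbut-2-enyl)phenol | COc1ccc(O)c(CC=C(C)C)c1CC(=C)/C=C/c1cc(OC)ccc1OC
A4 | alternative 2 | tetracyclic C7 ketone with C10=C11 methyl enol ether | CC(C)=CC[C@@]23C(=O)CC=C(OC)[C@@]21CC(C)=C[C@@H]3c2c(OC)ccc(OC)c21
A5 | alternative 3 | bicyclic cross-conjugated dienone (C13=C14, C15=O, C17=C18) with C6 prenyl, C7 ketone and C11 silyl ether | CC(C)=CC[C@@]23C(=O)CC[C@@H](O[Si](C)(C)C(C)(C)C)C2=CC(=O)C=C3
A6 | alternative 3 | arene-bridged tricyclic diketone with free hydroquinone | CC(C)=CC[C@@]23C(=O)CC[C@@H](O[Si](C)(C)C(C)(C)C)[C@@]21CC(=O)C[C@@H]3c2c(O)ccc(O)c21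
A7 | alternative 3 | hydroquinone | Oc1ccc(O)cc1
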